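## Retrosynthetic overview

1. Target ⇐ PMB ether ⇐ allylic sulfoxide: the primary allylic C–O bond and the E trisubstituted alkene come from a Mislow–Evans [2,3]-sigmatropic shift.
2. Allylic sulfide ⇐ α-chloro sulfide of a butenolide (fragment B) + 2-alkenylalane of a C18 enyne (fragment A): C–C bond made at the sulfur-bearing carbon.
3. Fragment B ⇐ (S)-α-hydroxy-γ-butyrolactone, which carries the only stereocentre: thiolate ring opening, Weinreb amide, alkoxymethyllithium, then ylide acylation/intramolecular Wittig.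
4. Fragment A ⇐ dihydro-β-ionone: ketone-to-alkyne, carboalumination/iodination (E alkene), Negishi coupling with a homopropargyl zinc reagent.
5. Rings: the cyclohexene ring is bought; the butenolide is the only ring formed (step 8), before fragment union (step 9) and the sigmatropic step (step 10).

Assumption: the stereocentre is (S) as read from the SMILES, and (S)-α-hydroxy-γ-butyrolactone (made from L-malic acid) and tributyl(iodomethyl)stannane are taken as commercial.

## Route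

Step 1
Reactants: 1 dihydro-β-ionone (4-(2,6,6-trimethylcyclohex-1-en-1-yl)butan-2-one)
Product: 3 2-(but-3-yn-1-yl)-1,3,3-trimethylcyclohex-1-ene, via enol phosphate 2 (not isolated)
Conditions: LiN(i-Pr)2 (1.05 equiv), THF, −78 °C; ClP(O)(OEt)2, −78 °C to rt; LiN(i-Pr)2 (2.3 equiv), −78 °C to rt; H2O
Reagents that add atoms: none
Why: The kinetic methyl enolate is trapped as its enol phosphate and excess amide base eliminates phosphate (Negishi ketone-to-alkyne conversion), with no stereocentre involved.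

Step 2
Reactants: 3 2-(but-3-yn-1-yl)-1,3,3-trimethylcyclohex-1-ene
Product: 5 2-[(3E)-4-iodo-3-methylbut-3-en-1-yl]-1,3,3-trimethylcyclohex-1-ene, via alkenylalane 4 (not isolated)
Conditions: Me3Al (2 equiv), Cp2ZrCl2 (0.25 equiv), CH2Cl2, 0 °C to rt; then I2, THF, −30 to 0 °C
Reagents that add atoms: trimethylaluminium (Me3Al), C[Al](C)C; iodine (I2), II
Why: Zirconium-catalysed syn-carboalumination (Negishi) puts methyl and aluminium cis with the metal at the terminus, and iodinolysis with retention fixes the E trisubstituted alkene.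

Step 3
Reactants: 5 2-[(3E)-4-iodo-3-methylbut-3-en-1-yl]-1,3,3-trimethylcyclohex-1-ene; 6 (4-bromobut-1-yn-1-yl)trimethylsilane
Product: 9 2-[(3E)-3-methyloct-3-en-7-yn-1-yl]-1,3,3-trimethylcyclohex-1-ene, via organozinc bromide 7 (not isolated), via silyl enyne 8 (not isolated)
Conditions: 6, Zn, LiCl, THF, 50 °C; then 5, Pd(PPh3)4 (3 mol%), THF, rt to 45 °C; then K2CO3 (0.2 equiv), MeOH, rt
Reagents that add atoms: none
Why: Negishi sp3–sp2 cross-coupling of the alkylzinc with the alkenyl iodide retains the alkene geometry, and methanolysis removes the alkynyl silyl group in the same pot.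

Step 4
Reactants: 10 (3S)-3-hydroxyoxolan-2-one ((S)-α-hydroxy-γ-butyrolactone)
Product: 11 (2S)-2-hydroxy-4-(phenylsulfanyl)butanoic acid
Conditions: PhSNa (1.2 equiv), DMF, 110 °C; then aq. HCl
Reagents that add atoms: sodium benzenethiolate (PhSNa), [Na+].[S-]c1ccccc1
Why: The soft thiolate opens the γ-lactone by SN2 attack at the O-bearing CH2 (alkyl–oxygen cleavage), so the purchased (S) carbinol centre is not touched.

Step 5
Reactants: 11 (2S)-2-hydroxy-4-(phenylsulfanyl)butanoic acid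
Product: 12 (2S)-2-hydroxy-N-methoxy-N-methyl-4-(phenylsulfanyl)butanamide
Conditions: MeNHOMe·HCl, EDC·HCl, HOBt (cat.), N-methylmorpholine, CH2Cl2, 0 °C to rt
Reagents that add atoms: N,O-dimethylhydroxylamine hydrochloride, CNOC.Cl
Why: Carbodiimide-mediated amidation gives the Weinreb amide under conditions that do not epimerise the α-hydroxy centre.

Step 6
Reactants: 13 (4-methoxyphenyl)methanol; 14 tributyl(iodomethyl)stannane
Product: 15 tributyl{[(4-methoxyphenyl)methoxy]methyl}stannane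
Conditions: NaH, THF/DMF, 0 °C to rt
Reagents that add atoms: none
Why: Williamson etherification of the sodium alkoxide with the primary iodide gives the stannane precursor of a protected hydroxymethyl anion.

Step 7
Reactants: 12 (2S)-2-hydroxy-N-methoxy-N-methyl-4-(phenylsulfanyl)butanamide; 15 tributyl{[(4-methoxyphenyl)methoxy]methyl}stannane
Product: 17 (3S)-3-hydroxy-1-[(4-methoxyphenyl)methoxy]-5-(phenylsulfanyl)pentan-2-one, via alkoxymethyllithium 16 (not isolated)
Conditions: 15 (2.3 equiv), n-BuLi (2.2 equiv), THF, −78 °C; then 12, −78 °C; aq. NH4Cl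
Reagents that add atoms: none
Why: Tin–lithium exchange gives the α-alkoxymethyllithium, of which one equivalent deprotonates the hydroxyl and the second adds once to the Weinreb amide through the chelated tetrahedral intermediate (acyl substitution), leaving the (S) centre intact.

Step 8
Reactants: 17 (3S)-3-hydroxy-1-[(4-methoxyphenyl)methoxy]-5-(phenylsulfanyl)pentan-2-one
Product: 19 (5S)-4-{[(4-methoxyphenyl)methoxy]methyl}-5-[2-(phenylsulfanyl)ethyl]furan-2(5H)-one, via ester ylide 18 (not isolated)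
Conditions: Ph3P=C=C=O (1.3 equiv), toluene, 90 °C
Reagents that add atoms: (triphenylphosphoranylidene)ketene, O=C=C=P(c1ccccc1)(c1ccccc1)c1ccccc1
Why: The hydroxyl adds to the ketenylidene ylide and the resulting ester ylide closes the butenolide by intramolecular Wittig olefination of the ketone (Bestmann tandem acylation–Wittig) under neutral conditions, so the adjacent stereocentre is retained.

Step 9
Reactants: 19 (5S)-4-{[(4-methoxyphenyl)methoxy]methyl}-5-[2-(phenylsulfanyl)ethyl]furan-2(5H)-one; 9 2-[(3E)-3-methyloct-3-en-7-yn-1-yl]-1,3,3-trimethylcyclohex-1-ene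
Product: 22 (5S)-4-{[(4-methoxyphenyl)methoxy]methyl}-5-[(6E)-7-methyl-3-methylidene-2-(phenylsulfanyl)-9-(2,6,6-trimethylcyclohex-1-en-1-yl)non-6-en-1-yl]furan-2(5H)-one as a mixture of epimers at the sulfur-bearing carbon, via chloro sulfide 20 (not isolated), via vinylalane 21 (not isolated)
Conditions: a) 9 (1.3 equiv), (i-Bu)2AlH (1.2 equiv), NiCl2(dppp) (3 mol%), THF, 0 °C to rt; b) 19, NCS (1.05 equiv), CH2Cl2, 0 °C to rt; c) b added to a, −78 to 0 °C
Reagents that add atoms: none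
Why: Nickel-catalysed Markovnikov hydroalumination gives the 2-alkenylalane, NCS α-chlorination gives a thionium-ion precursor, and Lewis-acid-assisted alkenylation of that thionium ion forms the C–C bond only at the sulfur-bearing carbon; the new centre is unselective and is erased in step 10.

Step 10
Reactants: 22 (5S)-4-{[(4-methoxyphenyl)methoxy]methyl}-5-[(6E)-7-methyl-3-methylidene-2-(phenylsulfanyl)-9-(2,6,6-trimethylcyclohex-1-en-1-yl)non-6-en-1-yl]furan-2(5H)-one
Product: 25 (5S)-5-[(2E,6E)-3-(hydroxymethyl)-7-methyl-9-(2,6,6-trimethylcyclohex-1-en-1-yl)nona-2,6-dien-1-yl]-4-{[(4-methoxyphenyl)methoxy]methyl}furan-2(5H)-one, via allylic sulfoxide 23 (not isolated), via sulfenate ester 24 (not isolated)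
Conditions: mCPBA (1.0 equiv), CH2Cl2, −78 °C; then P(OMe)3 (3 equiv), MeOH, −78 °C to rt
Reagents that add atoms: 3-chloroperoxybenzoic acid, OOC(=O)c1cccc(Cl)c1
Why: Chemoselective S-oxidation gives the allylic sulfoxide, whose Mislow–Evans [2,3]-sigmatropic rearrangement (envelope transition state, butenolide-bearing substituent pseudoequatorial) forms the primary allylic C–O bond and the E trisubstituted alkene, the sulfenate being cleaved irreversibly by the phosphite.

Step 11
Reactants: 25 (5S)-5-[(2E,6E)-3-(hydroxymethyl)-7-methyl-9-(2,6,6-trimethylcyclohex-1-en-1-yl)nona-2,6-dien-1-yl]-4-{[(4-methoxyphenyl)methoxy]methyl}furan-2(5H)-one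
Product: 26 (5S)-4-(hydroxymethyl)-5-[(2E,6E)-3-(hydroxymethyl)-7-methyl-9-(2,6,6-trimethylcyclohex-1-en-1-yl)nona-2,6-dien-1-yl]furan-2(5H)-one (target)
Conditions: DDQ (1.3 equiv), CH2Cl2/pH 7 buffer 10:1, 0 °C
Reagents that add atoms: none
Why: Oxidative PMB-ether cleavage by DDQ (benzylic hydride abstraction, then hydrolysis) frees the second primary alcohol without acid or base, so the butenolide stereocentre and the alkenes are not disturbed.

## Compound list

1 | dihydro-β-ionone, 4-(2,6,6-trimethylcyclohex-1-en-1-yl)butan-2-one | CC(=O)CCC1=C(C)CCCC1(C)C | starting material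
2 | diethyl 4-(2,6,6-trimethylcyclohex-1-en-1-yl)but-1-en-2-yl phosphate | C=C(CCC1=C(C)CCCC1(C)C)OP(=O)(OCC)OCC | intermediate
3 | 2-(but-3-yn-1-yl)-1,3,3-trimethylcyclohex-1-ene | C#CCCC1=C(C)CCCC1(C)C | intermediate
4 | dimethyl[(1E)-2-methyl-4-(2,6,6-trimethylcyclohex-1-en-1-yl)but-1-en-1-yl]alumane | C[Al](C)/C=C(\C)CCC1=C(C)CCCC1(C)C | intermediate
5 | 2-[(3E)-4-iodo-3-methylbut-3-en-1-yl]-1,3,3-trimethylcyclohex-1-ene | I/C=C(\C)CCC1=C(C)CCCC1(C)C | intermediate
6 | (4-bromobut-1-yn-1-yl)trimethylsilane | C[Si](C)(C)C#CCCBr | starting material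
7 | bromo[4-(trimethylsilyl)but-3-yn-1-yl]zinc | C[Si](C)(C)C#CCC[Zn]Br | intermediate
8 | trimethyl[(5E)-6-methyl-8-(2,6,6-trimethylcyclohex-1-en-1-yl)oct-5-en-1-yn-1-yl]silane | C[Si](C)(C)C#CCC/C=C(\C)CCC1=C(C)CCCC1(C)C | intermediate
9 | 2-[(3E)-3-methyloct-3-en-7-yn-1-yl]-1,3,3-trimethylcyclohex-1-ene | C#CCC/C=C(\C)CCC1=C(C)CCCC1(C)C | intermediate
10 | (3S)-3-hydroxyoxolan-2-one, (S)-α-hydroxy-γ-butyrolactone | O[C@H]1CCOC1=O | starting material
11 | (2S)-2-hydroxy-4-(phenylsulfanyl)butanoic acid | OC(=O)[C@@H](O)CCSc1ccccc1 | intermediate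
12 | (2S)-2-hydroxy-N-methoxy-N-methyl-4-(phenylsulfanyl)butanamide | CON(C)C(=O)[C@@H](O)CCSc1ccccc1 | intermediate
13 | (4-methoxyphenyl)methanol | COc1ccc(CO)cc1 | starting material
14 | tributyl(iodomethyl)stannane | CCCC[Sn](CCCC)(CCCC)CI | starting material
15 | tributyl{[(4-methoxyphenyl)methoxy]methyl}stannane | CCCC[Sn](CCCC)(CCCC)COCc1ccc(OC)cc1 | intermediate
16 | {[(4-methoxyphenyl)methoxy]methyl}lithium | [Li]COCc1ccc(OC)cc1 | intermediate
17 | (3S)-3-hydroxy-1-[(4-methoxyphenyl)methoxy]-5-(phenylsulfanyl)pentan-2-one | COc1ccc(COCC(=O)[C@@H](O)CCSc2ccccc2)cc1 | intermediate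
18 | (3S)-1-[(4-methoxyphenyl)methoxy]-2-oxo-5-(phenylsulfanyl)pentan-3-yl (triphenylphosphoranylidene)acetate | COc1ccc(COCC(=O)[C@@H](OC(=O)C=P(c2ccccc2)(c3ccccc3)c4ccccc4)CCSc5ccccc5)cc1 | intermediate
19 | (5S)-4-{[(4-methoxyphenyl)methoxy]methyl}-5-[2-(phenylsulfanyl)ethyl]furan-2(5H)-one | c1ccc(SCC[C@@H]2OC(=O)C=C2COCc3ccc(OC)cc3)cc1 | intermediate
20 | (5S)-5-[2-chloro-2-(phenylsulfanyl)ethyl]-4-{[(4-methoxyphenyl)methoxy]methyl}furan-2(5H)-one, both epimers at the chlorinated carbon | c1ccc(SC(Cl)C[C@@H]2OC(=O)C=C2COCc3ccc(OC)cc3)cc1 | intermediate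
21 | bis(2-methylpropyl)[(5E)-6-methyl-8-(2,6,6-trimethylcyclohex-1-en-1-yl)octa-1,5-dien-2-yl]alumane | C=C([Al](CC(C)C)CC(C)C)CC/C=C(\C)CCC1=C(C)CCCC1(C)C | intermediate
22 | (5S)-4-{[(4-methoxyphenyl)methoxy]methyl}-5-[(6E)-7-methyl-3-methylidene-2-(phenylsulfanyl)-9-(2,6,6-trimethylcyclohex-1-en-1-yl)non-6-en-1-yl]furan-2(5H)-one, both epimers at the sulfur-bearing carbon | C=C(CC/C=C(\C)CCC1=C(C)CCCC1(C)C)C(Sc2ccccc2)C[C@@H]3OC(=O)C=C3COCc4ccc(OC)cc4 | intermediate
23 | (5S)-4-{[(4-methoxyphenyl)methoxy]methyl}-5-[(6E)-7-methyl-3-methylidene-2-(phenylsulfinyl)-9-(2,6,6-trimethylcyclohex-1-en-1-yl)non-6-en-1-yl]furan-2(5H)-one, diastereomer mixture | C=C(CC/C=C(\C)CCC1=C(C)CCCC1(C)C)C(S(=O)c2ccccc2)C[C@@H]3OC(=O)C=C3COCc4ccc(OC)cc4 | intermediate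
24 | (5S)-4-{[(4-methoxyphenyl)methoxy]methyl}-5-[(2E,6E)-7-methyl-3-{[(phenylsulfanyl)oxy]methyl}-9-(2,6,6-trimethylcyclohex-1-en-1-yl)nona-2,6-dien-1-yl]furan-2(5H)-one | CC1=C(CC/C(C)=C/CC/C(=C\C[C@@H]2OC(=O)C=C2COCc3ccc(OC)cc3)COSc4ccccc4)C(C)(C)CCC1 | intermediate
25 | (5S)-5-[(2E,6E)-3-(hydroxymethyl)-7-methyl-9-(2,6,6-trimethylcyclohex-1-en-1-yl)nona-2,6-dien-1-yl]-4-{[(4-methoxyphenyl)methoxy]methyl}furan-2(5H)-one | CC1=C(CC/C(C)=C/CC/C(=C\C[C@@H]2OC(=O)C=C2COCc3ccc(OC)cc3)CO)C(C)(C)CCC1 | intermediate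
26 | (5S)-4-(hydroxymethyl)-5-[(2E,6E)-3-(hydroxymethyl)-7-methyl-9-(2,6,6-trimethylcyclohex-1-en-1-yl)nona-2,6-dien-1-yl]furan-2(5H)-one | CC1=C(CC/C(C)=C/CC/C(=C\C[C@@H]2OC(=O)C=C2CO)CO)C(C)(C)CCC1 | target

## Step count and risks

Total step count: 11. Longest linear sequence: 7 steps (from 10 through steps 4, 5, 7, 8, 9, 10 and 11).

Most likely to fail, first: step 9. The chloro sulfide 20 can lose HCl to a vinyl sulfide, and the aluminium Lewis acid may attack the butenolide or the PMB ether. The fallback makes the same C–C bond by carbonyl addition and sets out from 19 and from 21 (made from 9 as before). Oxidation of 19 with NaIO4 gives the sulfoxide F1, and Pummerer rearrangement (TFAA, 2,6-lutidine, then aq. NaHCO3) unmasks the aldehyde F2. Bromination of 21 with NBS gives the bromodiene F3. Nozaki–Hiyama–Kishi coupling of F2 with F3 (CrCl2, catalytic NiCl2, DMF) gives the allylic alcohol F4 as an epimer mixture. Hata thioetherification of F4 (PhSSPh, PBu3) with inversion comes back to the route at 22.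

Second: step 7. Acyl substitution on the lithium alkoxide of the hydroxy amide may stall or over-add. The fallback reaches the ketone by an addition/oxidation detour and sets out from 12. Silylation (TBSOTf, 2,6-lutidine) gives the silyl ether F5, and reduction with (i-Bu)2AlH at −78 °C gives the aldehyde F6. Addition of 16 gives the carbinol F7 (both epimers), Dess–Martin oxidation gives the silyloxy ketone F8, and HF·pyridine removes the silyl group to come back at 17.

Third: step 8. The ketenylidene-ylide annulation may be slow on this α,α'-dioxygenated ketone or may erode the γ-stereocentre at 90 °C. The fallback sets out from 17. Esterification with (diethoxyphosphoryl)acetic acid (DCC, DMAP) gives the phosphonoacetate F9, and intramolecular Horner–Wadsworth–Emmons olefination under Masamune–Roush conditions (LiCl, i-Pr2NEt, MeCN, rt) closes the butenolide and comes back at 19.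

Further compounds
F1 | step 9 | (5S)-4-{[(4-methoxyphenyl)methoxy]methyl}-5-[2-(phenylsulfinyl)ethyl]furan-2(5H)-one | O=S(CC[C@@H]1OC(=O)C=C1COCc2ccc(OC)cc2)c3ccccc3
F2 | step 9 | [(2S)-3-{[(4-methoxyphenyl)methoxy]methyl}-5-oxo-2,5-dihydrofuran-2-yl]acetaldehyde | O=CC[C@@H]1OC(=O)C=C1COCc2ccc(OC)cc2
F3 | step 9 | 2-[(3E)-7-bromo-3-methylocta-3,7-dien-1-yl]-1,3,3-trimethylcyclohex-1-ene | C=C(Br)CC/C=C(\C)CCC1=C(C)CCCC1(C)C
F4 | step 9 | (5S)-5-[(6E)-2-hydroxy-7-methyl-3-methylidene-9-(2,6,6-trimethylcyclohex-1-en-1-yl)non-6-en-1-yl]-4-{[(4-methoxyphenyl)methoxy]methyl}furan-2(5H)-one, both epimers at the carbinol | C=C(CC/C=C(\C)CCC1=C(C)CCCC1(C)C)C(O)C[C@@H]2OC(=O)C=C2COCc3ccc(OC)cc3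
F5 | step 7 | (2S)-2-[(tert-butyldimethylsilyl)oxy]-N-methoxy-N-methyl-4-(phenylsulfanyl)butanamide | CON(C)C(=O)[C@@H](O[Si](C)(C)C(C)(C)C)CCSc1ccccc1
F6 | step 7 | (2S)-2-[(tert-butyldimethylsilyl)oxy]-4-(phenylsulfanyl)butanal | O=C[C@@H](O[Si](C)(C)C(C)(C)C)CCSc1ccccc1
F7 | step 7 | (3S)-3-[(tert-butyldimethylsilyl)oxy]-1-[(4-methoxyphenyl)methoxy]-5-(phenylsulfanyl)pentan-2-ol, both epimers at C2 | COc1ccc(COCC(O)[C@@H](O[Si](C)(C)C(C)(C)C)CCSc2ccccc2)cc1
F8 | step 7 | (3S)-3-[(tert-butyldimethylsilyl)oxy]-1-[(4-methoxyphenyl)methoxy]-5-(phenylsulfanyl)pentan-2-one | COc1ccc(COCC(=O)[C@@H](O[Si](C)(C)C(C)(C)C)CCSc2ccccc2)cc1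
F9 | step 8 | (3S)-1-[(4-methoxyphenyl)methoxy]-2-oxo-5-(phenylsulfanyl)pentan-3-yl (diethoxyphosphoryl)acetate | COc1ccc(COCC(=O)[C@@H](OC(=O)CP(=O)(OCC)OCC)CCSc2ccccc2)cc1
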